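The readings are calculated with constants of no real substance; noise was put on by code.

Late in the amber run, between 120 min and 140 min, the flask turned 0.00188 min⁻¹ of amber's charge. Over its first 18 min, the violet run turned 0.00403 min⁻¹ in the same measure, so amber was slower. Yet the two held nearly the same starting material, 47.2% against 46.4% of amber's charge, and had been given the same free catalyst.

You asked for a quick number on the teal run, with the hunch that it follows amber. This is what I had:

| flask | starting material | free catalyst | product | time |
|---|---|---|---|---|
| amber | 0.0800 M | 0.00160 M |  |  |
| violet | 0.0400 M | 0.00160 M |  |  |
| ochre | 0.120 M | 0.00160 M |  |  |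
| blue | 0.0800 M | 0.00320 M |  |  |
| teal | 0.0800 M | 0.00160 M | 0.0400 M | 140 min |

| run | time / min | [product] / M |
|---|---|---|
| amber run | 18 | 0.0086 |
| amber run | 35 | 0.0156 |
| amber run | 52 | 0.0225 |
| amber run | 70 | 0.0288 |
| amber run | 88 | 0.0342 |
| amber run | 100 | 0.0365 |
| amber run | 120 | 0.0407 |
| amber run | 140 | 0.0437 |
| violet run | 18 | 0.0058 |
| violet run | 35 | 0.0101 |
| violet run | 52 | 0.0139 |
| violet run | 70 | 0.0181 |
| violet run | 88 | 0.0208 |
| violet run | 100 | 0.0220 |
| violet run | 120 | 0.0253 |
| violet run | 140 | 0.0265 |
| ochre run | 18 | 0.0099 |
| ochre run | 35 | 0.0186 |
| ochre run | 52 | 0.0270 |
| ochre run | 70 | 0.0356 |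
| ochre run | 88 | 0.0420 |
| ochre run | 100 | 0.0447 |
| ochre run | 120 | 0.0504 |
| ochre run | 140 | 0.0545 |
| blue run | 18 | 0.0367 |
| blue run | 35 | 0.0571 |
| blue run | 52 | 0.0669 |
| blue run | 70 | 0.0718 |
| blue run | 88 | 0.0737 |
| blue run | 100 | 0.0754 |
| blue run | 120 | 0.0760 |
| blue run | 140 | 0.0764 |

(each reading ± 4 × 10⁻⁴ M)

- Overall: starting material -> product, with free catalyst as catalyst.
- Constant volume, constant temperature.
- Bound and free are read together.
- An order is taken over about fifteen percent of the charge, up and down.
- A share of product counts the product that was charged too.

1. apparent order in [free catalyst] of the starting rate, round the charge of the amber run (the rate where two percent of its starting material have turned into product)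
2. apparent order in [starting material] of the starting rate, round the charge of the amber run (the rate where two percent of its starting material have turned into product) (one fixed amount of product, the same in the runs compared)
3. the violet run starts with 0.0400 M less of starting material than the amber run, and with no product. Compared where both hold the same amount of starting material, once fifteen percent of what the violet run was charged with has turned into product, is the violet run faster, slower or alike (within a tenth)?
4. product in the teal run at 140 min, as a share of the starting material charged

I took the ratio of those two rates, 0.466, as a reading with wide scatter. Against it I set exposure, the area under product share against time, which amber had gathered to 40.5 min by that late interval, counting violet's start as nil. The kill constant, a deactivation constant, is the fall in the logarithm of the rate per minute of exposure: 0.0189 min⁻¹.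

I then computed teal as amber plus a correction. Its charged product adds 70.0 min of exposure by 140 min, so, if product does the killing, teal's rate ends at 0.266 of amber's and averages 0.555 of it. My figure was 80.3%.

The forecast read the same shortfall otherwise: "the shortfall tracks time rather than product". It gave order 2.1 in free catalyst (1.8 to 2.3), order 0.5 in starting material (0.35 to 0.65), violet faster, and teal 104% (96% to 108%), which is 24 percentage points above my figure.

The simulation gave orders 2.5 and 0.48, violet faster, and teal 89.0%.

    free catalyst + starting material ⇌ catalyst-substrate complex, settled at all times (4.660 L mol⁻¹)
    catalyst-substrate complex + free catalyst → product + 2 free catalyst (1470 L mol⁻¹ min⁻¹)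
    free catalyst + product → spent catalyst + product (0.1332 L mol⁻¹ min⁻¹)
    free catalyst + impurity → spent catalyst

The step in which product turns free catalyst into spent catalyst held teal down: without it teal reaches 116%, not 89.0%. Teal made 39.0% of its charge, 0.713 of amber's share, against my 0.555. With the kill constant, the violet run's rate over the amber run's at the point of the third question, 2.7, asks for a difference of 51.9 min of exposure between those flasks; without that step the ratio is 1.0.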